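**Plan**

- Numbering: C1 is the CO2H carbon, C2 the CH2 next to it, C3–C6 the ring carbons (O2 on C3, O1 on C6), C7–C14 the side chain. Cuts, in order: C1 acid to primary alcohol; C3–H to a C3 peroxyketal; both ring bonds C5–C6 and O2–C3 together; C6–C7 and C8–ethyl (enone from an enyne); C9–C10 by [3,3] rearrangement.
- Enabling feature: C6 is a fully substituted peroxide carbon next to the C7=C8 alkene, so it is the carbon of an allyl-stabilised peroxycarbenium ion (C6=O1+–O2Si). In the 1,2-dioxane ring, C5 (CH2) and C3 (oxygen-bearing) stand 1,3 through C4, the donor/acceptor pattern of a ketone homoenolate, so C3–C4–C5 maps onto a 2-ethylcyclopropanol.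
- Forward: chain C7–C14 (steps 1–5), C6 peroxyketal (6–7), cyclopropane C3–C5 (8–10), then the only ring, the 1,2-dioxane, closes in one [3+3] annulation (11), followed by C3 reduction and C1 oxidation (12–14).
- Stereochemistry: C10 from ligand-controlled Et2Zn addition relayed through a Johnson–Claisen chair (which also gives 11E); 7E from syn-carbocupration/acylation; C4 from an enantioselective Kulinkovich cyclopropanation; C6 in the annulation (weakly controlled, epimer separated); C3 from axial hydride delivery to the cyclic peroxycarbenium ion.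

Key step: step 11

Assumption: one enantiomer of the TADDOL titanate of step 9 is taken to deliver the (1S,2R)-cyclopropanol; the sense of induction is not assigned in advance.

**Route**

Step 1
Reactants: 1 (E)-pent-2-enal
Product: 2 (3R,4E)-hept-4-en-3-ol
Conditions: Et2Zn (1.5 equiv), (2R)-(+)-3-exo-morpholinoisoborneol (4 mol%), hexane/toluene, 0 °C; aq. NH4Cl
Reagents that add atoms: diethylzinc, CC[Zn]CC
Why: Amino-alcohol-catalysed enantioselective addition of a dialkylzinc to an enal; the (2R)-ligand should direct ethyl transfer to the face that gives the (3R)-carbinol, and the E alkene is untouched.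

Step 2
Reactants: 2 (3R,4E)-hept-4-en-3-ol
Product: 3 ethyl (3R,4E)-3-ethylhept-4-enoate
Conditions: MeC(OEt)3 (5 equiv), EtCO2H (5 mol%), 140 °C, EtOH distilled off
Reagents that add atoms: triethyl orthoacetate, CC(OCC)(OCC)OCC
Why: Johnson–Claisen [3,3] rearrangement through a chair with the carbinol ethyl group equatorial, which should give the E alkene and transfer the C–O configuration suprafacially to the new C–C stereocentre (future C10, R).

Step 3
Reactants: 3 ethyl (3R,4E)-3-ethylhept-4-enoate
Product: 4 (3R,4E)-3-ethylhept-4-enal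
Conditions: i-Bu2AlH (1.05 equiv), CH2Cl2, −78 °C; aq. potassium sodium tartrate
Reagents that add atoms: none
Why: Partial reduction of an ester with i-Bu2AlH, which stops at the aldehyde because the tetrahedral aluminium hemiacetal survives at −78 °C; the stereocentre is β to the carbonyl and cannot epimerise.

Step 4
Reactants: 4 (3R,4E)-3-ethylhept-4-enal
Product: 5 (4R,5E)-4-ethyloct-5-en-1-yne
Conditions: dimethyl (1-diazo-2-oxopropyl)phosphonate, K2CO3, MeOH, 0 to 20 °C
Reagents that add atoms: dimethyl (1-diazo-2-oxopropyl)phosphonate, CC(=O)C(=[N+]=[N-])P(=O)(OC)OC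
Why: Ohira–Bestmann variant of the Seyferth–Gilbert homologation, which converts the aldehyde into the terminal alkyne under mild base without touching the β stereocentre or the alkene.

Step 5
Reactants: 5 (4R,5E)-4-ethyloct-5-en-1-yne
Product: 6 (4E,7R,8E)-5,7-diethylundeca-4,8-dien-3-one
Conditions: EtMgBr, CuBr·SMe2, Et2O/Me2S, −45 °C; then 5, −25 °C; then EtCOCl, Pd(PPh3)4 (3 mol%), THF, −20 to 20 °C
Reagents that add atoms: ethylmagnesium bromide, CC[Mg]Br; propanoyl chloride, CCC(=O)Cl
Why: Syn-carbocupration of a terminal alkyne (ethyl to the internal carbon, copper to the terminal one, cis) followed by Pd-catalysed acylation of the alkenylcopper with retention, so the acyl group ends cis to the new ethyl group (4E, the future 7E).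

Step 6
Reactants: 6 (4E,7R,8E)-5,7-diethylundeca-4,8-dien-3-one
Product: 7 (4E,7R,8E)-5,7-diethyl-3,3-dimethoxyundeca-4,8-diene
Conditions: MeOSiMe3 (2.5 equiv), TMSOTf (2 mol%), CH2Cl2, −78 °C; pyridine quench
Reagents that add atoms: methoxytrimethylsilane, CO[Si](C)(C)C
Why: Acetalization of a ketone with an alkoxysilane under silyl triflate catalysis, an aprotic low-temperature method that should avoid conjugate addition of methanol and migration of the C=C bond.

Step 7
Reactants: 7 (4E,7R,8E)-5,7-diethyl-3,3-dimethoxyundeca-4,8-diene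
Product: 9 triethyl{[(4E,7R,8E)-5,7-diethyl-3-methoxyundeca-4,8-dien-3-yl]peroxy}silane (both epimers at the ketal carbon), via methoxy hydroperoxide 8 (not isolated)
Conditions: anhydrous H2O2 in Et2O (5 equiv), pyridinium p-toluenesulfonate (5 mol%), −20 °C, then Et3N; then Et3SiCl, imidazole, DMF, 0 °C
Reagents that add atoms: hydrogen peroxide, OO; chlorotriethylsilane, CC[Si](Cl)(CC)CC
Why: Acid-catalysed exchange of one ketal methoxy group for hydrogen peroxide through the allyl-stabilised oxocarbenium ion (kinetic capture at the oxygen-bearing carbon), then O-silylation of the hydroperoxide; the new ketal centre forms as a mixture that is erased on ionisation in step 11.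

Step 8
Reactants: 10 methyl 3-hydroxypropanoate
Product: 11 methyl 3-[(tert-butyldiphenylsilyl)oxy]propanoate
Conditions: t-BuPh2SiCl, imidazole, CH2Cl2, 20 °C
Reagents that add atoms: tert-butyl(chloro)diphenylsilane, CC(C)(C)[Si](Cl)(c1ccccc1)c1ccccc1
Why: Standard silylation of a primary alcohol; the tert-butyldiphenylsilyl ether is chosen to survive the Grignard, silyl triflate and silane steps.

Step 9
Reactants: 11 methyl 3-[(tert-butyldiphenylsilyl)oxy]propanoate
Product: 12 (1S,2R)-1-{2-[(tert-butyldiphenylsilyl)oxy]ethyl}-2-ethylcyclopropan-1-ol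
Conditions: n-BuMgBr (2.4 equiv, slow addition), Ti(OiPr)4 premixed 1:1 with trans-2,2-dimethyl-α,α,α′,α′-tetraphenyl-1,3-dioxolane-4,5-dimethanol (TADDOL) (1.0 equiv, using the enantiomer that gives the (1S,2R)-cyclopropanol), THF, 0 to 20 °C; aq. NH4Cl
Reagents that add atoms: butylmagnesium bromide, CCCC[Mg]Br
Why: Kulinkovich cyclopropanation, in which the titanacyclopropane formed from two butyl groups acts as a 1,2-dicarbanion toward the ester; the cis relation of the two alkyl groups is intrinsic and the TADDOL titanate should set the absolute configuration (enantioselective Kulinkovich reaction), any minor enantiomer ending as a separable diastereomer after step 11.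

Step 10
Reactants: 12 (1S,2R)-1-{2-[(tert-butyldiphenylsilyl)oxy]ethyl}-2-ethylcyclopropan-1-ol
Product: 13 tert-butyl{2-[(1S,2R)-2-ethyl-1-[(trimethylsilyl)oxy]cyclopropyl]ethoxy}diphenylsilane
Conditions: Me3SiCl, Et3N, DMAP (cat.), CH2Cl2, 0 °C
Reagents that add atoms: chlorotrimethylsilane, C[Si](C)(C)Cl
Why: O-Silylation of the tertiary cyclopropanol under mild base, which gives the siloxycyclopropane (a masked ketone homoenolate) without ring opening.

Step 11
Reactants: 9 triethyl{[(4E,7R,8E)-5,7-diethyl-3-methoxyundeca-4,8-dien-3-yl]peroxy}silane (1.0 equiv); 13 tert-butyl{2-[(1S,2R)-2-ethyl-1-[(trimethylsilyl)oxy]cyclopropyl]ethoxy}diphenylsilane (1.3 equiv)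
Product: 14 tert-butyl(2-{(3R,4R,6S)-6-[(1E,4R,5E)-2,4-diethylocta-1,5-dien-1-yl]-4,6-diethyl-3-[(trimethylsilyl)oxy]-1,2-dioxan-3-yl}ethoxy)diphenylsilane
Conditions: TMSOTf (20 mol%), 2,6-di-tert-butyl-4-methylpyridine (30 mol%), CH2Cl2, −78 to −50 °C; Et3N quench; crude product carried on
Reagents that add atoms: none
Why: Proposed new method: TMSOTf removes methoxide from 9 to give the silylperoxy carbenium ion C6=O1(+)–O2SiEt3, stabilised by O1 and the C7=C8 alkene; the oxygen-activated C3–C5 σ bond of siloxycyclopropane 13 attacks C6 through its unsubstituted CH2 corner (C5), the three-membered ring opens to a silyloxycarbenium ion at C3, and the distal peroxy oxygen O2 closes on C3 with loss of Et3Si+ (released as Et3SiOTf, the chain carrier), so C5–C6 and O2–C3 form in one operation. The closest known reaction types are the Lewis-acid [3+2] annulation of silylperoxy carbenium ions with alkenes to 1,2-dioxolanes and the addition of cyclopropanol silyl ethers (homoenolate equivalents) to oxocarbenium ions; here the cyclopropane σ bond takes the place of the alkene π bond, which makes the annulation a formal [3+3]. The 1,2-dioxane closes 6-exo-trig (O2 onto the exocyclic C3=O+ bond). C4 is carried unchanged from the cyclopropane because no bond to it is broken (the less hindered C3–C5 bond cleaves, not C3–C4), and C3 should form as the anomerically favoured axial silyl ether but is re-ionised in step 12; C6 is set when C5 adds to the planar cation, and the only bias is the chair-like developing ring with both ethyl groups equatorial and the flat alkenyl group axial, so only modest selectivity for 6S is assumed and the 6R epimer is removed by chromatography after step 12. The step needs 1,2- and not 1,4-attack on the conjugated cation, which the fully substituted C8 and the higher charge at the oxygen-bearing C6 should secure, and it needs C–OMe ionisation to outrun O–O heterolysis (Hock/Criegee pathways), which the low temperature and the oxophilic silyl triflate should secure.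

Step 12
Reactants: 14 tert-butyl(2-{(3R,4R,6S)-6-[(1E,4R,5E)-2,4-diethylocta-1,5-dien-1-yl]-4,6-diethyl-3-[(trimethylsilyl)oxy]-1,2-dioxan-3-yl}ethoxy)diphenylsilane
Product: 15 tert-butyl(2-{(3S,4R,6S)-6-[(1E,4R,5E)-2,4-diethylocta-1,5-dien-1-yl]-4,6-diethyl-1,2-dioxan-3-yl}ethoxy)diphenylsilane
Conditions: Et3SiH (3 equiv), TMSOTf (0.3 equiv), 2,6-di-tert-butyl-4-methylpyridine (0.1 equiv), CH2Cl2, −78 °C
Reagents that add atoms: none
Why: Silane reduction of a cyclic (peroxy)ketal through the 1,2-dioxan-3-yl cation (ionic hydrogenation), with axial hydride delivery to the half-chair that keeps the C4 and C6 ethyl groups pseudo-equatorial (the flipped half-chair would set them syn-diaxial), so the C3 side chain ends equatorial and trans to the C4 ethyl group (3S).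

Step 13
Reactants: 15 tert-butyl(2-{(3S,4R,6S)-6-[(1E,4R,5E)-2,4-diethylocta-1,5-dien-1-yl]-4,6-diethyl-1,2-dioxan-3-yl}ethoxy)diphenylsilane
Product: 16 2-[(3S,4R,6S)-6-[(1E,4R,5E)-2,4-diethylocta-1,5-dien-1-yl]-4,6-diethyl-1,2-dioxan-3-yl]ethan-1-ol
Conditions: HF·pyridine, THF/pyridine, 0 to 20 °C
Reagents that add atoms: none
Why: Fluoride cleavage of the silyl ether under acidic, non-basic conditions, which avoids base-induced Kornblum–DeLaMare fragmentation of the peroxide at C3–H.

Step 14
Reactants: 16 2-[(3S,4R,6S)-6-[(1E,4R,5E)-2,4-diethylocta-1,5-dien-1-yl]-4,6-diethyl-1,2-dioxan-3-yl]ethan-1-ol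
Product: 17 2-[(3S,4R,6S)-6-[(1E,4R,5E)-2,4-diethylocta-1,5-dien-1-yl]-4,6-diethyl-1,2-dioxan-3-yl]acetic acid
Conditions: TEMPO (20 mol%), PhI(OAc)2 (2.5 equiv), MeCN/pH 7 buffer (1:1), 20 °C
Reagents that add atoms: water, O
Why: Oxoammonium (TEMPO) oxidation of the primary alcohol through the aldehyde hydrate to the carboxylic acid, conditions under which dialkyl peroxides and unactivated alkenes should persist.

**Compound list**

1 | (E)-pent-2-enal | CC/C=C/C=O | starting material
2 | (3R,4E)-hept-4-en-3-ol | CC[C@@H](O)/C=C/CC | intermediate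
3 | ethyl (3R,4E)-3-ethylhept-4-enoate | CC/C=C/[C@H](CC)CC(=O)OCC | intermediate
4 | (3R,4E)-3-ethylhept-4-enal | CC/C=C/[C@H](CC)CC=O | intermediate
5 | (4R,5E)-4-ethyloct-5-en-1-yne | CC/C=C/[C@H](CC)CC#C | intermediate
6 | (4E,7R,8E)-5,7-diethylundeca-4,8-dien-3-one | CC/C=C/[C@H](CC)C/C(=C/C(=O)CC)CC | intermediate
7 | (4E,7R,8E)-5,7-diethyl-3,3-dimethoxyundeca-4,8-diene | CC/C=C/[C@H](CC)C/C(=C/C(CC)(OC)OC)CC | intermediate
8 | (4E,7R,8E)-5,7-diethyl-3-methoxyundeca-4,8-dien-3-yl hydroperoxide (both C3 epimers; not isolated) | CC/C=C/[C@H](CC)C/C(=C/C(CC)(OC)OO)CC | intermediate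
9 | triethyl{[(4E,7R,8E)-5,7-diethyl-3-methoxyundeca-4,8-dien-3-yl]peroxy}silane (both C3 epimers) | CC/C=C/[C@H](CC)C/C(=C/C(CC)(OC)OO[Si](CC)(CC)CC)CC | intermediate
10 | methyl 3-hydroxypropanoate | COC(=O)CCO | starting material
11 | methyl 3-[(tert-butyldiphenylsilyl)oxy]propanoate | COC(=O)CCO[Si](c1ccccc1)(c1ccccc1)C(C)(C)C | intermediate
12 | (1S,2R)-1-{2-[(tert-butyldiphenylsilyl)oxy]ethyl}-2-ethylcyclopropan-1-ol | C1[C@@H](CC)[C@@]1(O)CCO[Si](c2ccccc2)(c2ccccc2)C(C)(C)C | intermediate
13 | tert-butyl{2-[(1S,2R)-2-ethyl-1-[(trimethylsilyl)oxy]cyclopropyl]ethoxy}diphenylsilane | C1[C@@H](CC)[C@@]1(O[Si](C)(C)C)CCO[Si](c2ccccc2)(c2ccccc2)C(C)(C)C | intermediate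
14 | tert-butyl(2-{(3R,4R,6S)-6-[(1E,4R,5E)-2,4-diethylocta-1,5-dien-1-yl]-4,6-diethyl-3-[(trimethylsilyl)oxy]-1,2-dioxan-3-yl}ethoxy)diphenylsilane | CC/C=C/[C@H](CC)C/C(=C/[C@]1(CC)C[C@@H](CC)[C@](O[Si](C)(C)C)(CCO[Si](c2ccccc2)(c2ccccc2)C(C)(C)C)OO1)CC | intermediate
15 | tert-butyl(2-{(3S,4R,6S)-6-[(1E,4R,5E)-2,4-diethylocta-1,5-dien-1-yl]-4,6-diethyl-1,2-dioxan-3-yl}ethoxy)diphenylsilane | CC/C=C/[C@H](CC)C/C(=C/[C@]1(CC)C[C@@H](CC)[C@H](CCO[Si](c2ccccc2)(c2ccccc2)C(C)(C)C)OO1)CC | intermediate
16 | 2-[(3S,4R,6S)-6-[(1E,4R,5E)-2,4-diethylocta-1,5-dien-1-yl]-4,6-diethyl-1,2-dioxan-3-yl]ethan-1-ol | CC/C=C/[C@H](CC)C/C(=C/[C@]1(CC)C[C@@H](CC)[C@H](CCO)OO1)CC | intermediate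
17 | 2-[(3S,4R,6S)-6-[(1E,4R,5E)-2,4-diethylocta-1,5-dien-1-yl]-4,6-diethyl-1,2-dioxan-3-yl]acetic acid | CC/C=C/[C@H](CC)C/C(=C/[C@]1(CC)C[C@@H](CC)[C@H](CC(=O)O)OO1)CC | target

**Count and risks**

Total step count: 14. Longest linear sequence: 11 (steps 1–7, then 11–14).

Steps most likely to fail:

1. Step 11 (Proposed new method). What may go wrong: poor facial selectivity at C6 when C5 adds to the planar cation; O–O heterolysis of the peroxyketal before C–C bond formation; attack of the cyclopropane at C8 instead of C6; simple ring opening of 13 to the ketone. Fallback by known chemistry, setting out from enone 6 and rejoining the route at target 17: 6 is treated with the Grignard reagent of separately prepared (S)-3-(bromomethyl)pent-1-ene F1 (Mg; then CeCl3, THF, −78 °C) to give, by 1,2-addition, the tertiary allylic alcohol F2 as both carbinol epimers. Cross-metathesis of its terminal vinyl group with methyl acrylate (second-generation Hoveyda–Grubbs catalyst) gives the hydroxy enoate F3. Acid-catalysed exchange of the tertiary allylic hydroxyl with hydrogen peroxide (H2O2, cat. H2SO4, Et2O, 0 °C) gives the tertiary allylic hydroperoxide F4. Et2NH in CF3CH2OH then closes the ring by intramolecular peroxy-Michael addition to the methyl ester F5 (3,4-trans expected from the reversible addition; C6 epimers separated), and LiOH in aqueous THF hydrolyses F5 to 17.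

2. Step 7. What may go wrong: conjugate capture of hydrogen peroxide at C8 of the allyl cation followed by closure to a five-membered cyclic peroxide; loss of the 4E geometry through a dienol ether. Fallback, setting out from enone 6 and rejoining at 14: kinetic enolisation of 6 (LiN(iPr)2, Et3SiCl, THF, −78 °C) gives the silyl dienol ether F6. Isayama–Mukaiyama-type peroxidation of the enol ether (Co(acac)2, O2, Et3SiH) gives the bis-silyl monoperoxyketal F7. F7 takes the place of 9 in step 11 (triethylsilanolate leaves instead of methoxide) and gives 14.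

3. Step 9. What may go wrong: erosion of enantioselectivity by a competing achiral titanium alkoxide cycle. Fallback, setting out from ester 11 and rejoining at 12: a racemic Kulinkovich reaction (n-BuMgBr, catalytic Ti(OiPr)4) gives the racemic cis-cyclopropanol F8. Esterification with (S)-2-methoxy-2-phenylacetic acid (carbodiimide, DMAP) and chromatographic separation of the diastereomers gives the ester F9. Methanolysis (K2CO3, MeOH, 0 °C) returns 12.

**Further compounds**

F1 | step 11 | (S)-3-(bromomethyl)pent-1-ene | BrC[C@@H](CC)C=C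
F2 | step 11 | (3R,6E,9R,10E)-3,5,7,9-tetraethyltrideca-1,6,10-trien-5-ol (both C5 epimers) | CC/C=C/[C@H](CC)C/C(=C/C(O)(CC)C[C@@H](CC)C=C)CC
F3 | step 11 | methyl (2E,4R,7E,10R,11E)-4,6,8,10-tetraethyl-6-hydroxytetradeca-2,7,11-trienoate (both C6 epimers) | CC/C=C/[C@H](CC)C/C(=C/C(O)(CC)C[C@@H](CC)/C=C/C(=O)OC)CC
F4 | step 11 | methyl (2E,4R,7E,10R,11E)-4,6,8,10-tetraethyl-6-hydroperoxytetradeca-2,7,11-trienoate (both C6 epimers) | CC/C=C/[C@H](CC)C/C(=C/C(OO)(CC)C[C@@H](CC)/C=C/C(=O)OC)CC
F5 | step 11 | methyl 2-[(3S,4R,6S)-6-[(1E,4R,5E)-2,4-diethylocta-1,5-dien-1-yl]-4,6-diethyl-1,2-dioxan-3-yl]acetate | CC/C=C/[C@H](CC)C/C(=C/[C@]1(CC)C[C@@H](CC)[C@H](CC(=O)OC)OO1)CC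
F6 | step 7 | triethyl{[(4E,7R,8E)-5,7-diethylundeca-2,4,8-trien-3-yl]oxy}silane (enol ether geometry not defined) | CC/C=C/[C@H](CC)C/C(=C/C(O[Si](CC)(CC)CC)=CC)CC
F7 | step 7 | triethyl{[(4E,7R,8E)-5,7-diethyl-3-[(triethylsilyl)peroxy]undeca-4,8-dien-3-yl]oxy}silane (both C3 epimers) | CC/C=C/[C@H](CC)C/C(=C/C(CC)(O[Si](CC)(CC)CC)OO[Si](CC)(CC)CC)CC
F8 | step 9 | racemic cis-1-{2-[(tert-butyldiphenylsilyl)oxy]ethyl}-2-ethylcyclopropan-1-ol, (1S,2R) and (1R,2S) | C1[C@@H](CC)[C@@]1(O)CCO[Si](c2ccccc2)(c2ccccc2)C(C)(C)C.C1[C@H](CC)[C@]1(O)CCO[Si](c2ccccc2)(c2ccccc2)C(C)(C)C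
F9 | step 9 | (1S,2R)-1-{2-[(tert-butyldiphenylsilyl)oxy]ethyl}-2-ethylcyclopropyl (2S)-2-methoxy-2-phenylacetate | C1[C@@H](CC)[C@@]1(OC(=O)[C@@H](OC)c2ccccc2)CCO[Si](c3ccccc3)(c3ccccc3)C(C)(C)C
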